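**Retrosynthetic overview**

1. Arene precursor: 5-bromo-o-vanillin (1) gives catechol 2 by Dakin oxidation and then o-quinone 3, which supplies the O–C=C–O unit; the bromine holds the side-chain position.
2. Key disconnection: both C–O bonds of the dioxane ring, back to quinone 3 and the C7=C8 alkene of sinapyl alcohol (4). Their catalytic enantioselective oxa-[4+2] union gives bromide 5 with both stereocentres.
3. Final disconnection: the aryl–alkenyl C–C bond, back to bromide 5 and alkenyl boronate 6 (Suzuki), giving target 7.
4. Ring order: the dioxane ring is the only ring built (step 3); both benzene rings are bought.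

Assumption: 4 and 6 are purchased as such, and (R)-TRIP is assumed to give the (2S,3S) series; if the opposite sense is found, (S)-TRIP is used with no other change.

**Route**

Step 1
Reactants: 1, 5-bromo-2-hydroxy-3-methoxybenzaldehyde
Product: 2, 5-bromo-3-methoxybenzene-1,2-diol
Conditions: 30% aq H2O2 (1.3 equiv), NaOH (1.1 equiv), H2O/THF, 0 °C → rt, N2; then 1 M HCl
Reagents that add atoms: hydrogen peroxide, OO
Why: Dakin oxidation – hydroperoxide adds to the o-hydroxybenzaldehyde, the aryl group migrates to oxygen and the formate is hydrolysed to the catechol; ArBr and OMe are inert.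

Step 2
Reactants: 2, 5-bromo-3-methoxybenzene-1,2-diol
Product: 3, 5-bromo-3-methoxycyclohexa-3,5-diene-1,2-dione (the o-quinone: C1=O, C2=O, OMe on C3, Br on C5)
Conditions: NaIO4 (1.1 equiv), CH2Cl2/H2O, 0 °C, 10 min; separate, dry (Na2SO4, then 4 Å MS), use the cold CH2Cl2 solution at once
Reagents that add atoms: none
Why: Periodate oxidation of a catechol to its o-quinone is fast and clean at 0 °C, and biphasic work-up gives a salt-free, acid-free solution that is used before the quinone can dimerise.

Step 3
Reactants: 3, 5-bromo-3-methoxy-o-benzoquinone (1.3 equiv); 4, (E)-sinapyl alcohol, 4-[(E)-3-hydroxyprop-1-enyl]-2,6-dimethoxyphenol (1.0 equiv)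
Product: 5, 4-[(2S,3S)-7-bromo-3-(hydroxymethyl)-5-methoxy-2,3-dihydro-1,4-benzodioxin-2-yl]-2,6-dimethoxyphenol (trans; aryl on C2, CH2OH on C3; O4 is the oxygen next to the OMe-bearing carbon)
Conditions: (R)-TRIP (10 mol %), 4 Å MS, CH2Cl2 (0.02 M), −50 °C, dark, 3 added over 2 h, then −50 → −30 °C
Reagents that add atoms: none
Why: Proposed new method: a chiral phosphoric acid-catalysed enantioselective inverse-electron-demand oxa-[4+2] of an o-quinone (O=C–C=O heterodiene) with a 4-hydroxystyrene – the catalyst P–OH binds the more basic C1=O of 3 (a doubly vinylogous ester through the 3-OMe) while P=O binds the phenolic OH of 4, so the vinylogous-enol β-carbon (C8) of 4 attacks the cross-conjugated, more electrophilic O2 (next to the OMe carbon, para to Br) on one enantioface in the chiral pocket (sets C3 = S), and the freed catechol O1–H then adds 1,6 to the phosphate-bound p-quinone methide anti to CH2OH (sets C2 = S; trans also follows from the E-alkene and is the thermodynamic isomer); the closest known reaction types are CPA-catalysed formal cycloadditions of hydroxystyrenes with quinone-type electrophiles, CPA-catalysed oxa-1,6-additions to in situ p-quinone methides, the uncatalysed racemic o-quinone/styrene hetero-Diels–Alder route to 1,4-benzodioxanes, and amine-catalysed enamine/o-quinone [4+2].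

Step 4
Reactants: 5, the (2S,3S)-7-bromo benzodioxane; 6, (E)-3-(4,4,5,5-tetramethyl-1,3,2-dioxaborolan-2-yl)prop-2-en-1-ol (1.5 equiv)
Product: 7, 4-[(2S,3S)-3-(hydroxymethyl)-7-[(E)-3-hydroxyprop-1-enyl]-5-methoxy-2,3-dihydro-1,4-benzodioxin-2-yl]-2,6-dimethoxyphenol (target)
Conditions: XPhos Pd G3 (3 mol %), K3PO4 (3 equiv), THF/H2O 4:1, degassed, 45 °C; aq NH4Cl work-up
Reagents that add atoms: none besides reactant 6 (OC/C=C/B1OC(C)(C)C(C)(C)O1), which delivers the C3H5O alkenyl unit
Why: Suzuki–Miyaura coupling of an unhindered aryl bromide with an (E)-alkenyl pinacol boronate proceeds with retention of alkene geometry and tolerates free OH groups; C3 is untouched, and any base-induced opening at C2 via the quinone methide re-closes to the trans ring.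

**Compound list**

1 | 5-bromo-2-hydroxy-3-methoxybenzaldehyde | O=Cc1cc(Br)cc(OC)c1O | starting material
2 | 5-bromo-3-methoxybenzene-1,2-diol | Oc1cc(Br)cc(OC)c1O | intermediate
3 | 5-bromo-3-methoxycyclohexa-3,5-diene-1,2-dione | O=C1C=C(Br)C=C(OC)C1=O | intermediate
4 | (E)-sinapyl alcohol | COc1cc(/C=C/CO)cc(OC)c1O | starting material
5 | 4-[(2S,3S)-7-bromo-3-(hydroxymethyl)-5-methoxy-2,3-dihydro-1,4-benzodioxin-2-yl]-2,6-dimethoxyphenol | COc1cc([C@@H]2Oc3cc(Br)cc(OC)c3O[C@H]2CO)cc(OC)c1O | intermediate
6 | (E)-3-(4,4,5,5-tetramethyl-1,3,2-dioxaborolan-2-yl)prop-2-en-1-ol | OC/C=C/B1OC(C)(C)C(C)(C)O1 | starting material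
7 | 4-[(2S,3S)-3-(hydroxymethyl)-7-[(E)-3-hydroxyprop-1-enyl]-5-methoxy-2,3-dihydro-1,4-benzodioxin-2-yl]-2,6-dimethoxyphenol | COc1cc([C@@H]2Oc3cc(/C=C/CO)cc(OC)c3O[C@H]2CO)cc(OC)c1O | target

**Totals**

Total steps: 4 (steps 2 and 3 are telescoped; the quinone is not isolated).
Longest linear sequence: 4 (1 → 2 → 3 → 5 → 7).

**Steps most likely to fail**

1. Step 3 (proposed new cycloaddition).
   - Risks: a racemic thermal or radical background reaction lowering ee; the opposite regiochemistry or C–C bonded (Michael/[3+2]) adducts; an unpredicted sense of induction. Regiochemistry would be checked by HMBC and ee raised by recrystallising 5.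
   - Fallback (known chemistry, different approach): set C3 by Jørgensen–Hayashi amine-catalysed epoxidation of 4-O-TBS-sinapaldehyde with H2O2, then NaBH4 reduction, silylation of the primary alcohol and acid-catalysed benzylic methanolysis of the epoxide. Join the resulting secondary alcohol to the free phenol of aldehyde 1 by Mitsunobu inversion. Reveal the second phenol by Baeyer–Villiger/Dakin oxidation of the aldehyde. Close the dioxane ring by desilylation and acid-mediated p-quinone-methide cyclisation (trans, thermodynamic), then run step 4 as written.

2. Step 2 (o-quinone generation).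
   - Risks: quinone 3 may dimerise, hydrate, or lose bromide by addition–elimination before it is consumed.
   - Fallback: replace the bromine placeholder with a formyl group. Oxidise commercial 3,4-dihydroxy-5-methoxybenzaldehyde to its more persistent, electron-poor o-quinone, carry out the cycloaddition, and build the side chain by Wittig olefination (Ph3P=CHCO2Et) and DIBAL-H reduction instead of cross-coupling. Regiochemistry must be re-verified because the formyl group is a competing director.

3. Step 4 (Suzuki coupling on the unprotected polyol).
   - Risks: phenoxide-triggered quinone-methide ring opening or hydration, protodeboronation, catalyst inhibition.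
   - Fallback: protect 5 as its bis-TBS ether so that no phenoxide can form, couple under neutral Stille conditions with (E)-3-(tributylstannyl)prop-2-en-1-ol, then remove the silyl groups with TBAF/AcOH.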